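At early times the electrophile and the nucleophile make acid set free at their full charged rate, so I asked first whether free base coming in from the gas could take that acid up as it appeared.

    electrophile + nucleophile ⇌ acid set free + product (K1 = 0.87, k1 = 27.4 M⁻¹ s⁻¹)
    nucleophile + acid set free ⇌ protonated nucleophile, settled at all times (K2 = 4900 M⁻¹)
    acid set free + free base ⇌ salt of the base, settled at all times (K3 = 4.7 × 10⁸ M⁻¹)
    crystals ⇌ acid set free, rate k4*(cs4 - [acid set free]) while solid is left; crystals form when [acid set free] > cs4 (cs4 = 2.7 mM, k4 = 36.9 s⁻¹)
    gas ⇌ free base, rate k5*(csat - [free base]) (k5 = 24.9 s⁻¹, csat = 0.16 mM)

common to all: electrophile 5.0 mM; gas 0.16 mM (held); time 3.0 s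

|  | nucleophile |
|---|---|
| north-west | 7.50 mM |
| north | 15.0 mM |
| west | 30.0 mM |

- part of the electrophile that has reacted at the end, north-west
- part of the electrophile that has reacted at the end, north
- part of the electrophile that has reacted at the end, west
- what raising the concentration of nucleophile from its lowest to its highest value here does to the part of the electrophile that has reacted (changes below 5 percentage points count as none) (it rises / no change / it falls)

- amounts and yields of acid set free count crystals too
- given per volume of solution although it is solid: crystals
- at the start none of free base is dissolved
- run time (north-west): 3.0 s

The forward step makes acid at the charge at 1.03 mM s⁻¹ in north-west, 2.05 mM s⁻¹ in north and 4.11 mM s⁻¹ in west, while free base enters an empty solution at 3.98 mM s⁻¹. In north the ratio is 0.516; I called this the base load, the rate of making acid over the rate of entry with no free base dissolved. West starts level with the entry, at 1.03, but its load falls as the partners are used.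

Free base adjusts within 0.0402 s, far shorter than the run, so I took entry equal to making, which gives c(free base) = csat·(1 − load), the load shrinking with the fractions of both partners left; in west this serves once the load is below one. With the fast salt balance, I paired the whole charge of electrophile as salt, the resting state of the acid, with free base at the level of north's starting load, an estimate and not a state of the flask, and got free acid of 1.37 × 10⁻⁴ mM, far below the solubility and far below K1·c(nucleophile), the measure of the way back when product equals electrophile. So I carried to all three flasks a plain irreversible second-order reaction, with the electrophile as limiting reagent, and committed to 40.6 %, 65.7 % and 89.1 %.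

The forecast gave 40.6 %, 65.7 % and 89.1 %, and for the trend it rises, holding that “free acid stays tiny, no crystals form”.

The simulation gave 40.6 %, 65.7 % and 89.1 %, and for the trend it rises, by 48 percentage points. In north at 3.00 s, with 34 % of the electrophile and 78 % of the nucleophile left, the load had shrunk to 0.138, which gives c(free base) = 0.138 mM; the reading was 0.138 mM. The neighbour is north read at 1.2 s, where the second-order reckoning gives 36.9 % and the flask gave 36.9 %. There 63 % of the electrophile and 88 % of the nucleophile were left, so the load was 0.286, which gives c(free base) = 0.114 mM, and the reading was 0.113 mM.

(The constants used here are those of an exercise; the run is a simulation.)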